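The vessel is the question here: one charge goes into a fed flask, a closed flask and two stirred tanks, and each is read for product.

all flasks: substrate 0.11 M; catalyst 5.6 mM; added ligand 3.2 mM
- teal: coupling partner 0.330 M (fed, over 64.0 min); time 80 min; all but coupling partner at the start; coupling partner goes in evenly over 64.0 min, the run ends at 80 min
- ochre: coupling partner 0.330 M; time 80 min; a closed flask charged with all of it at once and left for 80 min
- violet: coupling partner 0.330 M; a single well-mixed tank run continuously and read at steady state, 80 min in it on average
- green: coupling partner 0.330 M; one stirred flow tank at steady state, fed with the mixture as stated, mean residence time 400 min

    substrate + coupling partner + catalyst → catalyst + product (k1 = 0.231 M⁻² s⁻¹)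
    catalyst + added ligand ⇌ idle complex, settled at all times (K2 = 5400 M⁻¹)
    coupling partner → decomposed reagent (k3 = 3.58 × 10⁻⁴ s⁻¹)

- the stated concentrations are those of everything mixed, before any reaction; amounts are the same in each set-up
- the feed brings no volume worth counting
- run time (teal): 80 min

- the set-up with the highest amount of product at the outlet or at the end, in percent of the substrate put in ("none" if the first two lie within 2 percentage points) (teal / ochre / violet / green / none)
- amount of product at the outlet or at the end, in percent of the substrate put in, teal
- amount of product at the outlet or at the end, in percent of the substrate put in, ochre
- amount of product at the outlet or at the end, in percent of the substrate put in, violet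
- amount of product at the outlet or at the end, in percent of the substrate put in, green

I started in the closed flask, ochre, with the bench rule for an excess. Coupling partner stands at 3.00 equivalents, so I held it constant and treated substrate as pseudo-first-order. With catalyst as charged the half-life is 27 min, the run lasts 2.96 half-lives, and 12.8% of the substrate should remain.

That rule stops at a fork. I followed one molecule of coupling partner: it either couples or decomposes, and both steps are first order in it, so its own concentration cancels from the odds. Binding constant times catalyst is 30, far above one, so I subtracted the added ligand and kept 2.40 mM of free catalyst. The odds then hang on 0.646 M, the even-odds level: the substrate concentration at which a molecule of coupling partner is as likely to couple as to decompose. The chance of coupling is substrate over substrate plus that level.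

The level is 5.87 times the charged substrate, so the chance at the start in ochre is 14.6%. Against decomposition alone, coupling partner lives 46.6 min, less than the run, so I reckoned about 0.271 M used in ochre. That chance would make 0.0394 M of product. At the substrate left after half of that, the chance is 12.3%, and I committed to 30.2% for ochre. In teal the feed leaves its coupling partner 48.0 min on average, less than ochre's 80 min, so I put teal below ochre. The tanks I left unreckoned.

The forecast named ochre, with 27.5% for teal, 34% for ochre, 24.4% for violet and 30.9% for green, holding that “Charging it all at once in the closed flask gives the largest exposure”.

The simulation put ochre first at 34.0%, then green at 30.9%, teal at 27.2% and violet at 24.4%, so ochre stood 3.8 percentage points above my reckoning. Free catalyst in ochre stood at 46.6% of the charge, more than the 42.9% I had subtracted down to, and with it the even-odds level reckons to 0.593 M. In a neighbour of ochre charged with 0.0095 M of catalyst, 67.3% of that catalyst stood free, so the level reckons to 0.243 M and the chance runs from 31.2% at the start to 15.2% at the end. That neighbour turned 60.5% of its substrate into product, an amount equal to 22.8% of the coupling partner it used.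

(Its constants belong to no real substance; the rest is arithmetic.)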